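**Plan**

1. The target is 3-(4-hydroxy-3-methoxybenzyl)-4-(4-hydroxy-2-methoxyphenyl)-6,8-dimethoxynaphthalene-2,7-diol, numbered C1 (H), C2 (OH), C3 (benzyl), C4 (aryl); ring A is C4a–C8a, ring B is C1–C4.
2. Enabling feature: the C3=C4 bond of ring B plus the benzylic carbon on C3 is the retron of an alkyne–carbonyl metathesis. C4 is a diaryl ketone carbon, C3 the tether-side alkyne carbon, and the benzylic carbon the distal alkyne carbon, which takes over the ketone oxygen as an aroyl C=O.
3. Cuts, in retrosynthetic order: C3=C4 (metathesis), C2–C3 (acetylide plus arylacetaldehyde), C4–aryl (aryllithium plus aldehyde), C1–C8a (Stille allylation; the alkene is later cleaved to the C1–C2 unit).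
4. Forward: ring A from syringaldehyde is brominated, allylated and arylated to the benzophenone; the alkyne arm from vanillin is added; FeCl3 closes ring B; desilylation, oxidation with aromatisation and one hydrogenation finish the naphthol.
5. Stereochemistry: the target has no stereocentre; the C2 carbinol centre of the intermediates is racemic and disappears when ring B aromatises.

Key step: step 12

Assumption: the target SMILES has no stereodescriptor, so the C4–aryl axis is treated as configurationally undefined; chiral intermediates are carried as racemates or diastereomer mixtures, and bicyclic compounds keep the target numbering.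

**Route**

Step 1
Reactants: 1 syringaldehyde
Product: 2 4-(benzyloxy)-3,5-dimethoxybenzaldehyde
Conditions: BnBr, K2CO3, DMF, 60 °C
Reagents that add atoms: benzyl bromide, BrCc1ccccc1
Why: Williamson ether synthesis on the phenoxide installs a benzyl ether that survives all later steps and falls off in the final hydrogenation.

Step 2
Reactants: 2 4-(benzyloxy)-3,5-dimethoxybenzaldehyde
Product: 3 4-(benzyloxy)-2-bromo-3,5-dimethoxybenzaldehyde
Conditions: NBS, DMF, rt
Reagents that add atoms: N-bromosuccinimide, O=C1CCC(=O)N1Br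
Why: Electrophilic aromatic bromination should go to the equivalent C2/C6 positions, each ortho and para to a methoxy group, and the first bromine deactivates the ring against a second.

Step 3
Reactants: 3 4-(benzyloxy)-2-bromo-3,5-dimethoxybenzaldehyde
Product: 4 2-allyl-4-(benzyloxy)-3,5-dimethoxybenzaldehyde
Conditions: allylSnBu3, Pd(PPh3)4 (5 mol %), toluene, 110 °C
Reagents that add atoms: allyltributylstannane, C=CC[Sn](CCCC)(CCCC)CCCC
Why: Stille coupling, in which zerovalent palladium inserts into the C–Br bond activated by the ortho formyl group and allyl transfer from tin followed by reductive elimination forms the future C1–C8a bond.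

Step 4
Reactants: 5 4-bromo-3-methoxyphenol
Product: 6 4-(benzyloxy)-1-bromo-2-methoxybenzene
Conditions: BnBr, K2CO3, acetone, reflux
Reagents that add atoms: benzyl bromide, BrCc1ccccc1
Why: Williamson ether synthesis masks the phenol before metalation.

Step 5
Reactants: 6 4-(benzyloxy)-1-bromo-2-methoxybenzene; 4 2-allyl-4-(benzyloxy)-3,5-dimethoxybenzaldehyde
Product: 8 racemic [2-allyl-4-(benzyloxy)-3,5-dimethoxyphenyl][4-(benzyloxy)-2-methoxyphenyl]methanol, via aryllithium 7 (not isolated)
Conditions: n-BuLi, THF, −78 °C; then 4, −78 to 0 °C; aq. NH4Cl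
Reagents that add atoms: none
Why: Bromine–lithium exchange gives an aryllithium held by the ortho methoxy group, and its 1,2-addition to the aldehyde forms the C4–aryl bond; the new carbinol centre is racemic and is removed in step 6.

Step 6
Reactants: 8 racemic [2-allyl-4-(benzyloxy)-3,5-dimethoxyphenyl][4-(benzyloxy)-2-methoxyphenyl]methanol
Product: 9 [2-allyl-4-(benzyloxy)-3,5-dimethoxyphenyl][4-(benzyloxy)-2-methoxyphenyl]methanone
Conditions: Dess–Martin periodinane, CH2Cl2, rt
Reagents that add atoms: none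
Why: Dess–Martin oxidation of a doubly benzylic secondary alcohol to the diaryl ketone is fast and leaves the allyl group and benzyl ethers untouched.

Step 7
Reactants: 9 [2-allyl-4-(benzyloxy)-3,5-dimethoxyphenyl][4-(benzyloxy)-2-methoxyphenyl]methanone
Product: 11 2-{3-(benzyloxy)-6-[4-(benzyloxy)-2-methoxybenzoyl]-2,4-dimethoxyphenyl}acetaldehyde, via vicinal diol 10 (not isolated)
Conditions: OsO4 (2 mol %), NaIO4, 2,6-lutidine, dioxane/H2O, rt; used crude in step 10
Reagents that add atoms: OsO4, O=[Os](=O)(=O)=O (delivers the aldehyde oxygen; its oxygen is restored by NaIO4, [Na+].[O-]I(=O)(=O)=O)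
Why: Lemieux–Johnson oxidation dihydroxylates the only alkene and cleaves the diol in the same flask, and 2,6-lutidine keeps the medium near neutral so that the enolisable keto aldehyde should survive.

Step 8
Reactants: 12 vanillin
Product: 13 4-(benzyloxy)-3-methoxybenzaldehyde
Conditions: BnBr, K2CO3, DMF, 60 °C
Reagents that add atoms: benzyl bromide, BrCc1ccccc1
Why: Williamson ether synthesis protects the phenol as the same hydrogenolysable benzyl ether used elsewhere.

Step 9
Reactants: 13 4-(benzyloxy)-3-methoxybenzaldehyde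
Product: 15 1-(benzyloxy)-4-ethynyl-2-methoxybenzene, via diazoalkene 14 (not isolated)
Conditions: dimethyl (1-diazo-2-oxopropyl)phosphonate, K2CO3, MeOH, rt
Reagents that add atoms: Ohira–Bestmann reagent, COP(=O)(OC)C(=[N+]=[N-])C(C)=O
Why: Ohira–Bestmann variant of the Seyferth–Gilbert homologation, in which the diazoalkene formed by olefination loses N2 and the carbene rearranges by 1,2-shift to the terminal alkyne, a reliable process for non-enolisable aryl aldehydes.

Step 10
Reactants: 15 1-(benzyloxy)-4-ethynyl-2-methoxybenzene; 11 2-{3-(benzyloxy)-6-[4-(benzyloxy)-2-methoxybenzoyl]-2,4-dimethoxyphenyl}acetaldehyde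
Product: 17 racemic [4-(benzyloxy)-2-{4-[4-(benzyloxy)-3-methoxyphenyl]-2-hydroxybut-3-yn-1-yl}-3,5-dimethoxyphenyl][4-(benzyloxy)-2-methoxyphenyl]methanone, via lithium acetylide 16 (not isolated)
Conditions: n-BuLi, THF, −78 °C; then 11, −78 °C; aq. NH4Cl
Reagents that add atoms: none
Why: 1,2-Addition of a lithium acetylide forms the C2–C3 bond at the aldehyde, which is far more electrophilic than the hindered, electron-rich diaryl ketone; the C2 centre needs no control because it is lost on aromatisation.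

Step 11
Reactants: 17 racemic [4-(benzyloxy)-2-{4-[4-(benzyloxy)-3-methoxyphenyl]-2-hydroxybut-3-yn-1-yl}-3,5-dimethoxyphenyl][4-(benzyloxy)-2-methoxyphenyl]methanone
Product: 18 racemic [4-(benzyloxy)-2-{4-[4-(benzyloxy)-3-methoxyphenyl]-2-[(tert-butyldimethylsilyl)oxy]but-3-yn-1-yl}-3,5-dimethoxyphenyl][4-(benzyloxy)-2-methoxyphenyl]methanone
Conditions: TBSCl, imidazole, DMF, rt
Reagents that add atoms: tert-butyldimethylsilyl chloride, CC(C)(C)[Si](C)(C)Cl
Why: Imidazole-promoted silylation of the unhindered secondary propargylic alcohol blocks Meyer–Schuster rearrangement and hemiketal formation with the ketone, and gives a bulky, weakly Lewis-basic ether.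

Step 12
Reactants: 18 racemic [4-(benzyloxy)-2-{4-[4-(benzyloxy)-3-methoxyphenyl]-2-[(tert-butyldimethylsilyl)oxy]but-3-yn-1-yl}-3,5-dimethoxyphenyl][4-(benzyloxy)-2-methoxyphenyl]methanone
Product: 20 racemic {7-(benzyloxy)-4-[4-(benzyloxy)-2-methoxyphenyl]-2-[(tert-butyldimethylsilyl)oxy]-6,8-dimethoxy-1,2-dihydronaphthalen-3-yl}[4-(benzyloxy)-3-methoxyphenyl]methanone, via fused oxetene 19 (not isolated)
Conditions: FeCl3 (anhydrous, 15 mol %), ClCH2CH2Cl, rt to 60 °C
Reagents that add atoms: none
Why: FeCl3, a trivalent iron Lewis acid, should bind the diaryl ketone oxygen, and the tether-side alkyne carbon then attacks the carbonyl carbon (future C4), closing ring B in a 6-exo-dig mode with the vinyl cation on the exocyclic carbon, where the 4-benzyloxy-3-methoxyphenyl group stabilises it. The cation collapses with the iron alkoxide to the fused oxetene 19, whose electrocyclic ring opening (the second half of a formal (2+2)/retro-(2+2) sequence) forms the C3=C4 bond and leaves the oxygen on the former distal alkyne carbon as the aroyl carbonyl. The closest known reaction type is the Lewis-acid-catalysed intramolecular alkyne–carbonyl metathesis of aryl-tethered aryl alkynes, which gives 3-acyl-1,2-dihydronaphthalenes. No lasting stereocentre is created: C2 is carried as the racemate and the transient C4 centre of 19 vanishes on ring opening. The step needs attack through the tether-side carbon, which the six-membered ring size and the cation-stabilising aryl group on the distal carbon secure, and it must outrun ionisation of the propargylic C–O bond, which is slowed because that carbon has no aryl group and the bulky silyl ether is a poor Lewis base. In the product the C3 aroyl group disfavours an allyl cation at C2 and so should hold back loss of silanol.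

Step 13
Reactants: 20 racemic {7-(benzyloxy)-4-[4-(benzyloxy)-2-methoxyphenyl]-2-[(tert-butyldimethylsilyl)oxy]-6,8-dimethoxy-1,2-dihydronaphthalen-3-yl}[4-(benzyloxy)-3-methoxyphenyl]methanone
Product: 21 racemic {7-(benzyloxy)-4-[4-(benzyloxy)-2-methoxyphenyl]-2-hydroxy-6,8-dimethoxy-1,2-dihydronaphthalen-3-yl}[4-(benzyloxy)-3-methoxyphenyl]methanone
Conditions: Bu4NF, AcOH, THF, 0 °C to rt
Reagents that add atoms: none
Why: Fluoride-mediated desilylation, buffered with acetic acid so that the liberated alkoxide is protonated at once and base-induced loss of water from the 1,2-dihydronaphthalen-2-ol is avoided.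

Step 14
Reactants: 21 racemic {7-(benzyloxy)-4-[4-(benzyloxy)-2-methoxyphenyl]-2-hydroxy-6,8-dimethoxy-1,2-dihydronaphthalen-3-yl}[4-(benzyloxy)-3-methoxyphenyl]methanone
Product: 23 {7-(benzyloxy)-4-[4-(benzyloxy)-2-methoxyphenyl]-2-hydroxy-6,8-dimethoxynaphthalen-3-yl}[4-(benzyloxy)-3-methoxyphenyl]methanone, via keto tautomer 22 (not isolated)
Conditions: Dess–Martin periodinane (1.1 equiv), pyridine, CH2Cl2, 0 °C to rt
Reagents that add atoms: none
Why: Dess–Martin oxidation of the secondary allylic alcohol gives a naphthalen-2(1H)-one that enolises toward C1 at once because this makes ring B aromatic, and the hydrogen bond from the new naphthol to the C3 aroyl group should protect it from further oxidation.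

Step 15
Reactants: 23 {7-(benzyloxy)-4-[4-(benzyloxy)-2-methoxyphenyl]-2-hydroxy-6,8-dimethoxynaphthalen-3-yl}[4-(benzyloxy)-3-methoxyphenyl]methanone
Product: 26 3-(4-hydroxy-3-methoxybenzyl)-4-(4-hydroxy-2-methoxyphenyl)-6,8-dimethoxynaphthalene-2,7-diol, via triphenol ketone 24 (not isolated), via triphenol carbinol 25 (not isolated)
Conditions: H2 (1–4 atm), 10% Pd/C, EtOAc/MeOH, cat. HCl, rt
Reagents that add atoms: none
Why: Catalytic hydrogenolysis cleaves the three aryl benzyl ethers, and under acid the diaryl ketone is hydrogenated to a carbinol whose benzylic C–O bond, flanked by an ortho-hydroxy and a para-hydroxy aryl group, is hydrogenolysed to the methylene group.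

**Compound list**

1 | syringaldehyde (4-hydroxy-3,5-dimethoxybenzaldehyde) | COc1cc(C=O)cc(OC)c1O | starting material
2 | 4-(benzyloxy)-3,5-dimethoxybenzaldehyde | COc1cc(C=O)cc(OC)c1OCc1ccccc1 | intermediate
3 | 4-(benzyloxy)-2-bromo-3,5-dimethoxybenzaldehyde | COc1cc(C=O)c(Br)c(OC)c1OCc1ccccc1 | intermediate
4 | 2-allyl-4-(benzyloxy)-3,5-dimethoxybenzaldehyde | COc1cc(C=O)c(CC=C)c(OC)c1OCc1ccccc1 | intermediate
5 | 4-bromo-3-methoxyphenol | COc1cc(O)ccc1Br | starting material
6 | 4-(benzyloxy)-1-bromo-2-methoxybenzene | COc1cc(OCc2ccccc2)ccc1Br | intermediate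
7 | [4-(benzyloxy)-2-methoxyphenyl]lithium (formed in the flask) | COc1cc(OCc2ccccc2)ccc1[Li] | intermediate
8 | racemic [2-allyl-4-(benzyloxy)-3,5-dimethoxyphenyl][4-(benzyloxy)-2-methoxyphenyl]methanol | COc1cc(C(O)c2ccc(OCc3ccccc3)cc2OC)c(CC=C)c(OC)c1OCc1ccccc1 | intermediate
9 | [2-allyl-4-(benzyloxy)-3,5-dimethoxyphenyl][4-(benzyloxy)-2-methoxyphenyl]methanone | COc1cc(C(=O)c2ccc(OCc3ccccc3)cc2OC)c(CC=C)c(OC)c1OCc1ccccc1 | intermediate
10 | racemic [4-(benzyloxy)-2-(2,3-dihydroxypropyl)-3,5-dimethoxyphenyl][4-(benzyloxy)-2-methoxyphenyl]methanone (formed in the flask) | COc1cc(C(=O)c2ccc(OCc3ccccc3)cc2OC)c(CC(O)CO)c(OC)c1OCc1ccccc1 | intermediate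
11 | 2-{3-(benzyloxy)-6-[4-(benzyloxy)-2-methoxybenzoyl]-2,4-dimethoxyphenyl}acetaldehyde | COc1cc(C(=O)c2ccc(OCc3ccccc3)cc2OC)c(CC=O)c(OC)c1OCc1ccccc1 | intermediate
12 | vanillin (4-hydroxy-3-methoxybenzaldehyde) | COc1cc(C=O)ccc1O | starting material
13 | 4-(benzyloxy)-3-methoxybenzaldehyde | COc1cc(C=O)ccc1OCc1ccccc1 | intermediate
14 | 1-(benzyloxy)-4-(2-diazoethenyl)-2-methoxybenzene (diazoalkene, formed in the flask) | COc1cc(C=C=[N+]=[N-])ccc1OCc1ccccc1 | intermediate
15 | 1-(benzyloxy)-4-ethynyl-2-methoxybenzene | COc1cc(C#C)ccc1OCc1ccccc1 | intermediate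
16 | {[4-(benzyloxy)-3-methoxyphenyl]ethynyl}lithium (formed in the flask) | COc1cc(C#C[Li])ccc1OCc1ccccc1 | intermediate
17 | racemic [4-(benzyloxy)-2-{4-[4-(benzyloxy)-3-methoxyphenyl]-2-hydroxybut-3-yn-1-yl}-3,5-dimethoxyphenyl][4-(benzyloxy)-2-methoxyphenyl]methanone | COc1cc(C(=O)c2ccc(OCc3ccccc3)cc2OC)c(CC(O)C#Cc2ccc(OCc3ccccc3)c(OC)c2)c(OC)c1OCc1ccccc1 | intermediate
18 | racemic [4-(benzyloxy)-2-{4-[4-(benzyloxy)-3-methoxyphenyl]-2-[(tert-butyldimethylsilyl)oxy]but-3-yn-1-yl}-3,5-dimethoxyphenyl][4-(benzyloxy)-2-methoxyphenyl]methanone | COc1cc(C(=O)c2ccc(OCc3ccccc3)cc2OC)c(CC(O[Si](C)(C)C(C)(C)C)C#Cc2ccc(OCc3ccccc3)c(OC)c2)c(OC)c1OCc1ccccc1 | intermediate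
19 | oxetene (formed in the flask, diastereomer mixture): 2H-oxete fused across C3–C4 of the ring A/ring B core; C4 carries the ring oxygen and the 4-benzyloxy-2-methoxyphenyl group, C3 is double-bonded to the oxete carbon bearing the 4-benzyloxy-3-methoxyphenyl group, C2 keeps the silyl ether | COc1cc2c(c(OC)c1OCc1ccccc1)CC(O[Si](C)(C)C(C)(C)C)C1=C(c3ccc(OCc4ccccc4)c(OC)c3)OC12c1ccc(OCc3ccccc3)cc1OC | intermediate
20 | racemic {7-(benzyloxy)-4-[4-(benzyloxy)-2-methoxyphenyl]-2-[(tert-butyldimethylsilyl)oxy]-6,8-dimethoxy-1,2-dihydronaphthalen-3-yl}[4-(benzyloxy)-3-methoxyphenyl]methanone | COc1cc2c(c(OC)c1OCc1ccccc1)CC(O[Si](C)(C)C(C)(C)C)C(C(=O)c1ccc(OCc3ccccc3)c(OC)c1)=C2c1ccc(OCc3ccccc3)cc1OC | intermediate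
21 | racemic {7-(benzyloxy)-4-[4-(benzyloxy)-2-methoxyphenyl]-2-hydroxy-6,8-dimethoxy-1,2-dihydronaphthalen-3-yl}[4-(benzyloxy)-3-methoxyphenyl]methanone | COc1cc2c(c(OC)c1OCc1ccccc1)CC(O)C(C(=O)c1ccc(OCc3ccccc3)c(OC)c1)=C2c1ccc(OCc3ccccc3)cc1OC | intermediate
22 | 7-(benzyloxy)-3-[4-(benzyloxy)-3-methoxybenzoyl]-4-[4-(benzyloxy)-2-methoxyphenyl]-6,8-dimethoxynaphthalen-2(1H)-one (keto tautomer, formed in the flask) | COc1cc2c(c(OC)c1OCc1ccccc1)CC(=O)C(C(=O)c1ccc(OCc3ccccc3)c(OC)c1)=C2c1ccc(OCc3ccccc3)cc1OC | intermediate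
23 | {7-(benzyloxy)-4-[4-(benzyloxy)-2-methoxyphenyl]-2-hydroxy-6,8-dimethoxynaphthalen-3-yl}[4-(benzyloxy)-3-methoxyphenyl]methanone | COc1cc2c(c(OC)c1OCc1ccccc1)cc(O)c(C(=O)c1ccc(OCc3ccccc3)c(OC)c1)c2-c1ccc(OCc3ccccc3)cc1OC | intermediate
24 | [2,7-dihydroxy-4-(4-hydroxy-2-methoxyphenyl)-6,8-dimethoxynaphthalen-3-yl](4-hydroxy-3-methoxyphenyl)methanone (formed in the flask) | COc1cc(C(=O)c2c(O)cc3c(OC)c(O)c(OC)cc3c2-c2ccc(O)cc2OC)ccc1O | intermediate
25 | racemic 3-[hydroxy(4-hydroxy-3-methoxyphenyl)methyl]-4-(4-hydroxy-2-methoxyphenyl)-6,8-dimethoxynaphthalene-2,7-diol (formed in the flask) | COc1cc(C(O)c2c(O)cc3c(OC)c(O)c(OC)cc3c2-c2ccc(O)cc2OC)ccc1O | intermediate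
26 | 3-(4-hydroxy-3-methoxybenzyl)-4-(4-hydroxy-2-methoxyphenyl)-6,8-dimethoxynaphthalene-2,7-diol (CNP0000246.0) | COc1cc(Cc2c(O)cc3c(OC)c(O)c(OC)cc3c2-c2ccc(O)cc2OC)ccc1O | target

**Count**

Total steps: 15.
Longest linear sequence: 12 steps (steps 1, 2, 3, 5, 6, 7, 10, 11, 12, 13, 14, 15, from syringaldehyde).

**Steps most likely to fail**

Step 12. The metathesis may lose out to Lewis-acid ionisation of the propargylic C–O bond, to loss of silanol from the product with aromatisation to a naphthalene lacking the C2 oxygen, or to sluggish activation of the hindered, electron-rich diaryl ketone. The fallback closes ring B by a classical aldol route; it sets out from 17 and comes back at 26. Hydrogenation of 17 over Pd/C poisoned with Ph2S (H2, EtOAc) should saturate the alkyne while sparing the aryl benzyl ethers and the diaryl ketone, giving racemic [4-(benzyloxy)-2-{4-[4-(benzyloxy)-3-methoxyphenyl]-2-hydroxybutyl}-3,5-dimethoxyphenyl][4-(benzyloxy)-2-methoxyphenyl]methanone F1. Dess–Martin oxidation gives 1-{3-(benzyloxy)-6-[4-(benzyloxy)-2-methoxybenzoyl]-2,4-dimethoxyphenyl}-4-[4-(benzyloxy)-3-methoxyphenyl]butan-2-one F2. KOH in EtOH at reflux should then bring about intramolecular aldol condensation of the C3 methylene onto the diaryl ketone, and dehydration and tautomerisation give 7-(benzyloxy)-3-[4-(benzyloxy)-3-methoxybenzyl]-4-[4-(benzyloxy)-2-methoxyphenyl]-6,8-dimethoxynaphthalen-2-ol F3, whose C3 substituent is already a benzyl group. Hydrogenolysis of the three benzyl ethers (H2, Pd/C, EtOAc/MeOH) then gives 26.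

Step 10. Deprotonation of the doubly activated benzylic position of keto aldehyde 11 by the acetylide, or self-condensation of 11 before it is used, may compete with addition. The fallback masks the aldehyde as a lactol; it sets out from 8 and comes back at 18. Lemieux–Johnson cleavage of 8 (OsO4, NaIO4, 2,6-lutidine, dioxane/H2O) gives an aldehyde that the benzhydrylic hydroxyl traps as the six-membered lactol 6-(benzyloxy)-1-[4-(benzyloxy)-2-methoxyphenyl]-5,7-dimethoxy-3,4-dihydro-1H-isochromen-3-ol F4. An excess of lithium acetylide 16 (THF, −78 °C to 0 °C) opens the lactol and adds to the aldehyde, giving the diol 1-{3-(benzyloxy)-6-[[4-(benzyloxy)-2-methoxyphenyl](hydroxy)methyl]-2,4-dimethoxyphenyl}-4-[4-(benzyloxy)-3-methoxyphenyl]but-3-yn-2-ol F5 as a diastereomer mixture. TBSCl and imidazole should silylate the unhindered propargylic hydroxyl in preference to the doubly ortho-flanked benzhydrylic one, giving [4-(benzyloxy)-2-{4-[4-(benzyloxy)-3-methoxyphenyl]-2-[(tert-butyldimethylsilyl)oxy]but-3-yn-1-yl}-3,5-dimethoxyphenyl][4-(benzyloxy)-2-methoxyphenyl]methanol F6. Dess–Martin oxidation of the remaining carbinol merges the diastereomers into 18.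

Step 15. Hydrogenolysis of the hindered, hydrogen-bonded diaryl ketone may stall at the ketone or carbinol stage after the benzyl ethers are gone, or forcing it may start to saturate the electron-rich rings. The fallback separates the two tasks; it sets out from 23 and comes back at 26. Hydrogenolysis in neutral EtOAc (H2, Pd/C, rt) is limited to the benzyl ethers and gives triphenol ketone 24 as an isolated compound. Ionic hydrogenation with Et3SiH in CF3CO2H/CH2Cl2 then reduces the protonated ketone through carbinol 25 and its quinone-methide-like cation to the methylene group of 26. This detour makes no compound outside the list (entry F0).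

**Further compounds**

F1 | step 12 | racemic [4-(benzyloxy)-2-{4-[4-(benzyloxy)-3-methoxyphenyl]-2-hydroxybutyl}-3,5-dimethoxyphenyl][4-(benzyloxy)-2-methoxyphenyl]methanone | COc1cc(C(=O)c2ccc(OCc3ccccc3)cc2OC)c(CC(O)CCc2ccc(OCc3ccccc3)c(OC)c2)c(OC)c1OCc1ccccc1
F2 | step 12 | 1-{3-(benzyloxy)-6-[4-(benzyloxy)-2-methoxybenzoyl]-2,4-dimethoxyphenyl}-4-[4-(benzyloxy)-3-methoxyphenyl]butan-2-one | COc1cc(C(=O)c2ccc(OCc3ccccc3)cc2OC)c(CC(=O)CCc2ccc(OCc3ccccc3)c(OC)c2)c(OC)c1OCc1ccccc1
F3 | step 12 | 7-(benzyloxy)-3-[4-(benzyloxy)-3-methoxybenzyl]-4-[4-(benzyloxy)-2-methoxyphenyl]-6,8-dimethoxynaphthalen-2-ol | COc1cc(Cc2c(O)cc3c(OC)c(OCc4ccccc4)c(OC)cc3c2-c2ccc(OCc3ccccc3)cc2OC)ccc1OCc1ccccc1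
F4 | step 10 | 6-(benzyloxy)-1-[4-(benzyloxy)-2-methoxyphenyl]-5,7-dimethoxy-3,4-dihydro-1H-isochromen-3-ol (racemic diastereomer mixture) | COc1cc2c(c(OC)c1OCc1ccccc1)CC(O)OC2c1ccc(OCc2ccccc2)cc1OC
F5 | step 10 | 1-{3-(benzyloxy)-6-[[4-(benzyloxy)-2-methoxyphenyl](hydroxy)methyl]-2,4-dimethoxyphenyl}-4-[4-(benzyloxy)-3-methoxyphenyl]but-3-yn-2-ol (racemic diastereomer mixture) | COc1cc(C(O)c2ccc(OCc3ccccc3)cc2OC)c(CC(O)C#Cc2ccc(OCc3ccccc3)c(OC)c2)c(OC)c1OCc1ccccc1
F6 | step 10 | [4-(benzyloxy)-2-{4-[4-(benzyloxy)-3-methoxyphenyl]-2-[(tert-butyldimethylsilyl)oxy]but-3-yn-1-yl}-3,5-dimethoxyphenyl][4-(benzyloxy)-2-methoxyphenyl]methanol (racemic diastereomer mixture) | COc1cc(C(O)c2ccc(OCc3ccccc3)cc2OC)c(CC(O[Si](C)(C)C(C)(C)C)C#Cc2ccc(OCc3ccccc3)c(OC)c2)c(OC)c1OCc1ccccc1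
F0 | step 15 | none | none
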